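## Retrosynthetic overview

1. Numbering follows benzofuran (O1, C2, C3, C3a, C4–C7, C7a). Ring A is the syringyl ring on C2, ring B the benzo ring, ring C the five-membered O-heterocycle, and ring D the resorcinol ring.
2. The four hydroxyl groups travel as TBS ethers and are released in one final desilylation. The C5–CH= bond of the stilbene is cut by a Heck reaction into a 5-bromo-2,3-dihydrobenzofuran and 3,5-bis(silyloxy)styrene.
3. Ring C is cut at O1–C2 and C3–C3a, giving bis-silylated (E)-sinapyl alcohol and the ortho-quinone diazide 4-bromo-6-diazo-2-methoxycyclohexa-2,4-dien-1-one. In the forward sense, one enantioselective dirhodium-carbene formal [3+2] cycloaddition makes both bonds, ring C and both stereocentres.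
4. Two features make this possible. O1 sits on C7a next to C3a, so O1–C7a–C3a of ring B is a masked α-oxo carbene (C7 carries OMe, C5 the coupling handle). C2 is benzylic to ring A, whose para oxygen at C4' can carry the charge as a para-quinone-methide-type cation, which dictates C3-to-carbene and O1-to-C2 bonding.
5. Rings A, B and D are bought as arenes. Ring B is dearomatised to the diazo dienone (nitration, reduction and diazotisation of 4-bromoguaiacol) and rearomatises as ring C, the only ring made, closes.

Key step: step 5

Assumption: the facial sense of Rh2(S-TCPTTL)4 with this carbene class is not known, so the (S)-ligand series is written, and the mirror-image catalyst Rh2(R-TCPTTL)4 would replace it if a trial run points to the (2S,3R) series. By CIP analysis of the given SMILES the target is the trans-(2R,3S) isomer.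

## Route

Step 1
Reactants: 1 4-bromo-2-methoxyphenol
Product: 2 4-bromo-2-methoxy-6-nitrophenol
Conditions: HNO3 (65%, 1.05 equiv), AcOH, 0–10 °C
Reagents that add atoms: nitric acid, O[N+](=O)[O-]
Why: Electrophilic aromatic nitration should be directed by the free hydroxyl group to its only open ortho position, because the para position carries bromine and the other ortho position carries OMe.

Step 2
Reactants: 2 4-bromo-2-methoxy-6-nitrophenol
Product: 3 2-amino-4-bromo-6-methoxyphenol
Conditions: H2 (1 atm), sulfided 5% Pt/C, EtOAc, rt
Reagents that add atoms: none
Why: Chemoselective catalytic hydrogenation of a nitroarene, in which the sulfided platinum catalyst should suppress hydrodebromination; the air-sensitive aminophenol is used at once.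

Step 3
Reactants: 3 2-amino-4-bromo-6-methoxyphenol
Product: 5 4-bromo-6-diazo-2-methoxycyclohexa-2,4-dien-1-one, via diazonium chloride 4 (not isolated)
Conditions: NaNO2, 2 M aq HCl, 0 °C; then NaHCO3 to pH 7–8, extraction into CH2Cl2, 0 °C, dark; kept as a dried solution
Reagents that add atoms: sodium nitrite, [Na+].[O-]N=O (the outer diazo nitrogen); hydrogen chloride, Cl (only the counter-ion of 4)
Why: Diazotisation of an ortho-aminophenol followed by deprotonation of the acidic ortho-hydroxy diazonium ion is the standard preparation of neutral diazo oxides (ortho-quinone diazides).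

Step 4
Reactants: 6 (E)-sinapyl alcohol
Product: 7 (E)-sinapyl alcohol bis-TBS ether, silylated at the phenolic oxygen and at the primary allylic oxygen
Conditions: TBSCl (2.5 equiv), imidazole (5 equiv), DMF, 0 °C to rt
Reagents that add atoms: tert-butyldimethylsilyl chloride, CC(C)(C)[Si](C)(C)Cl
Why: Imidazole-promoted silyl ether formation should mask both O–H bonds, which would otherwise undergo carbene O–H insertion, while keeping a para oxygen donor on ring A.

Step 5
Reactants: 5 4-bromo-6-diazo-2-methoxycyclohexa-2,4-dien-1-one; 7 (E)-sinapyl alcohol bis-TBS ether
Product: 10 (2R,3S)-5-bromo-2-[4-(tert-butyldimethylsilyloxy)-3,5-dimethoxyphenyl]-3-[(tert-butyldimethylsilyloxy)methyl]-7-methoxy-2,3-dihydrobenzofuran, via rhodium carbene 8 (not isolated), via zwitterion 9 (not isolated)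
Conditions: Rh2(S-TCPTTL)4 = dirhodium tetrakis[N-tetrachlorophthaloyl-(S)-tert-leucinate] (1 mol %), 7 (1.0 equiv), 5 (1.5 equiv, CH2Cl2 solution added over 6 h), 4 Å MS, CH2Cl2, 0 °C to rt, dark
Reagents that add atoms: none
Why: Proposed new method: the dirhodium catalyst expels N2 from 5 to give the electrophilic quinoid carbene 8, the CH2OTBS-bearing alkene carbon of 7 (future C3) attacks the carbene carbon (future C3a) while positive charge builds up on the other alkene carbon (future C2), and release of the catalyst rearomatises ring B to the phenolate/benzylic cation 9, whose O1 collapses onto C2. The closest known reaction types are the dirhodium-catalysed formal [3+2] cycloadditions of cyclic 2-diazo-1,3-diketones and of 1-diazonaphthalen-2(1H)-ones with styrenes and enol ethers to dihydrofurans, and asymmetric cyclopropanations with the same phthalimido-tert-leucinate catalysts; new here are the monocyclic diazo oxide, the E-1,2-disubstituted styrene and the enantiocontrol. Ring C, the only ring closed, forms by 5-exo-trig attack of O1 on the exocyclic C2=C1' bond of the para-quinone-methide-like resonance form of 9, driven by charge annihilation. C3 is set in the C3–C3a bond-forming event, while the carbene is still held in the chiral pocket built by the four tetrachlorophthalimido walls, which should leave only one enantiotopic face of the alkene able to reach the carbene carbon. C2 is set relative to C3, because closure through the conformer with ring A anti to CH2OTBS corresponds both to suprafacial addition to the E-alkene and to the more stable 2,3-trans isomer, so kinetic and thermodynamic preferences coincide. The step needs regioselectivity (secured by the para silyloxy group of ring A, which places the cation at C2), site selectivity on ring B (secured because the diazo carbon is the only carbene site, with C7 and C5 occupied by OMe and Br) and chemoselectivity over O–H insertion and carbene dimerisation (secured by the silyl ethers and the slow addition of 5).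

Step 6
Reactants: 11 3,5-dihydroxybenzaldehyde
Product: 12 3,5-bis(tert-butyldimethylsilyloxy)benzaldehyde
Conditions: TBSCl (2.4 equiv), imidazole (5 equiv), DMF, rt
Reagents that add atoms: tert-butyldimethylsilyl chloride, CC(C)(C)[Si](C)(C)Cl
Why: Imidazole-promoted silylation of both phenols puts ring D in the same protecting-group family as the rest of the molecule, so a single final deprotection suffices.

Step 7
Reactants: 12 3,5-bis(tert-butyldimethylsilyloxy)benzaldehyde
Product: 13 3,5-bis(tert-butyldimethylsilyloxy)styrene
Conditions: Ph3PCH3Br, n-BuLi, THF, 0 °C; then 12, 0 °C to rt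
Reagents that add atoms: methyltriphenylphosphonium bromide, C[P+](c1ccccc1)(c1ccccc1)c1ccccc1.[Br-] (the CH2 group)
Why: Wittig methylenation with a preformed, salt-tolerant ylide should convert the aldehyde into the terminal alkene without touching the aryl silyl ethers.

Step 8
Reactants: 10 (2R,3S)-5-bromo-dihydrobenzofuran bis-TBS ether; 13 3,5-bis(tert-butyldimethylsilyloxy)styrene
Product: 14 tetra-TBS ether of gnetucleistol F, (2R,3S), E-stilbene
Conditions: Pd2(dba)3 (2.5 mol %), [(t-Bu)3PH]BF4 (10 mol %), Cy2NMe (1.5 equiv), 1,4-dioxane, 70 °C
Reagents that add atoms: none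
Why: Mizoroki–Heck reaction, in which oxidative addition of zerovalent palladium into the unhindered C5–Br bond, syn insertion at the unsubstituted alkene terminus of 13 and syn β-hydride elimination should give the E-stilbene without touching the silyl ethers or C2/C3.

Step 9
Reactants: 14 tetra-TBS ether of gnetucleistol F
Product: 15 gnetucleistol F, (2R,3S)
Conditions: TBAF (5 equiv), AcOH (5 equiv), THF, 0 °C to rt
Reagents that add atoms: none
Why: Fluoride-mediated cleavage of all four silyl ethers, with acetic acid buffering to keep the ring A phenol protonated so that opening of ring C to a para-quinone methide, the only path that could scramble C2, should be suppressed.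

## Compound list

1 | 4-bromo-2-methoxyphenol | COc1cc(Br)ccc1O | starting material
2 | 4-bromo-2-methoxy-6-nitrophenol | COc1cc(Br)cc([N+](=O)[O-])c1O | intermediate
3 | 2-amino-4-bromo-6-methoxyphenol | COc1cc(Br)cc(N)c1O | intermediate
4 | 5-bromo-2-hydroxy-3-methoxybenzenediazonium chloride (not isolated) | COc1cc(Br)cc([N+]#N)c1O.[Cl-] | intermediate
5 | 4-bromo-6-diazo-2-methoxycyclohexa-2,4-dien-1-one | COC1=CC(Br)=CC(=[N+]=[N-])C1=O | intermediate
6 | (E)-sinapyl alcohol | COc1cc(/C=C/CO)cc(OC)c1O | starting material
7 | (E)-sinapyl alcohol bis-TBS ether | COc1cc(/C=C/CO[Si](C)(C)C(C)(C)C)cc(OC)c1O[Si](C)(C)C(C)(C)C | intermediate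
8 | dirhodium-bound 4-bromo-2-methoxy-6-oxocyclohexa-2,4-dienylidene (not isolated; only the carbene-bearing Rh atom drawn, ligands omitted) | COC1=CC(Br)=CC(=[Rh])C1=O | intermediate
9 | ring-opened zwitterion, ring B phenolate with the benzylic cation at C2, C3 configured as in 10 (not isolated) | COc1cc([CH+][C@H](CO[Si](C)(C)C(C)(C)C)c2cc(Br)cc(OC)c2[O-])cc(OC)c1O[Si](C)(C)C(C)(C)C | intermediate
10 | (2R,3S)-5-bromo-2-[4-(TBSO)-3,5-dimethoxyphenyl]-3-(TBSO-methyl)-7-methoxy-2,3-dihydrobenzofuran | COc1cc([C@@H]2Oc3c(OC)cc(Br)cc3[C@H]2CO[Si](C)(C)C(C)(C)C)cc(OC)c1O[Si](C)(C)C(C)(C)C | intermediate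
11 | 3,5-dihydroxybenzaldehyde | O=Cc1cc(O)cc(O)c1 | starting material
12 | 3,5-bis(tert-butyldimethylsilyloxy)benzaldehyde | O=Cc1cc(O[Si](C)(C)C(C)(C)C)cc(O[Si](C)(C)C(C)(C)C)c1 | intermediate
13 | 3,5-bis(tert-butyldimethylsilyloxy)styrene | C=Cc1cc(O[Si](C)(C)C(C)(C)C)cc(O[Si](C)(C)C(C)(C)C)c1 | intermediate
14 | tetra-TBS ether of gnetucleistol F, (2R,3S), E | COc1cc([C@@H]2Oc3c(OC)cc(/C=C/c4cc(O[Si](C)(C)C(C)(C)C)cc(O[Si](C)(C)C(C)(C)C)c4)cc3[C@H]2CO[Si](C)(C)C(C)(C)C)cc(OC)c1O[Si](C)(C)C(C)(C)C | intermediate
15 | gnetucleistol F, (2R,3S), E | COc1cc([C@@H]2Oc3c(OC)cc(/C=C/c4cc(O)cc(O)c4)cc3[C@H]2CO)cc(OC)c1O | target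

## Step count and risks

Total step count: 9.

Longest linear sequence: 6 (steps 1, 2, 3, 5, 8, 9).

**Step 5 (labelled step).**
- What may go wrong:
  - The E-1,2-disubstituted alkene may capture the carbene too slowly, so that carbene dimerisation or insertion into the allylic C–H bonds next to the silyl ether takes over.
  - A hydride shift in the zwitterion may erase C3.
  - Facial selectivity in the catalyst pocket may be poor.
- Fallback: it sets out from 6 and comes back at 15, and it uses the known biomimetic phenol oxidative β–5 cross-coupling.
  - Compound 6 and commercial isorhapontigenin (COc1cc(/C=C/c2cc(O)cc(O)c2)ccc1O) are oxidised together with Ag2O in acetone/CH2Cl2 at rt in the dark.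
  - The side-chain β-carbon of the sinapyl radical should couple with the free ortho carbon of the stilbene guaiacyl ring. Rearomatisation and closure of the phenol onto the para-quinone methide should then give the racemic trans-dihydrobenzofuran, that is 15 together with the mirror-image compound (2S,3R)-gnetucleistol F F1.
  - Homodimers are removed by chromatography, and the enantiomers are separated on a polysaccharide-based chiral stationary phase to return 15.

**Step 3.**
- What may go wrong: the diazonium ion may undergo azo coupling with unreacted electron-rich aminophenol during the aqueous diazotisation, and the neutral diazo oxide may decompose during extraction and handling.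
- Fallback: it sets out from 3 and comes back at 5.
  - Aprotic diazotisation with t-BuONO and HBF4·OEt2 in Et2O/MeCN at −10 °C should precipitate the filterable, storable salt 5-bromo-2-hydroxy-3-methoxybenzenediazonium tetrafluoroborate F2, which can be washed free of amine.
  - Immediately before step 5 the salt is stirred with powdered K2CO3 in CH2Cl2 at 0 °C and the filtrate is fed directly by syringe pump.
  - Compound 5 is thus released only on demand and is never concentrated.

**Step 8.**
- What may go wrong: oxidative addition into the electron-rich C5–Br bond may be slow, aryl silyl ethers may be lost on prolonged heating with amine, and insertion with the opposite regiochemistry may give a 1,1-diarylethene.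
- Fallback: it sets out from 13 (and 10) and comes back at 14, replacing alkene insertion by transmetalation.
  - Cross-metathesis of 13 with vinylboronic acid pinacol ester (second-generation Grubbs catalyst, CH2Cl2, 40 °C) should give (E)-2-[3,5-bis(tert-butyldimethylsilyloxy)styryl]-4,4,5,5-tetramethyl-1,3,2-dioxaborolane F3.
  - Suzuki–Miyaura coupling of F3 with 10 (Pd(dppf)Cl2, K3PO4, THF/H2O, 50 °C) should transfer the preformed E-alkene and give 14.

Further compounds
F1 | step 5 | (2S,3R)-gnetucleistol F, the enantiomer formed beside 15 in the racemate | COc1cc([C@H]2Oc3c(OC)cc(/C=C/c4cc(O)cc(O)c4)cc3[C@@H]2CO)cc(OC)c1O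
F2 | step 3 | 5-bromo-2-hydroxy-3-methoxybenzenediazonium tetrafluoroborate | COc1cc(Br)cc([N+]#N)c1O.F[B-](F)(F)F
F3 | step 8 | (E)-2-[3,5-bis(tert-butyldimethylsilyloxy)styryl]-4,4,5,5-tetramethyl-1,3,2-dioxaborolane | CC1(C)OB(/C=C/c2cc(O[Si](C)(C)C(C)(C)C)cc(O[Si](C)(C)C(C)(C)C)c2)OC1(C)C
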